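**Retrosynthetic overview**
1. Target 5 is the mono-acetate of the C2-symmetric anti diol 3, configuration (3S,5S) as read from the SMILES. The two carbinol OH groups of 3 are homotopic, so the only disconnection needed is the acetate C(acyl)–O bond: any single aliphatic O-acetylation, and any later 1,3-acyl shift, gives 5.
2. The difficulty in that C–O bond formation is selectivity (aliphatic OH over two phenols, mono over di). It is addressed with a catalyst that activates only a chelating 1,3-diol.
3. Diol 3 comes from tetrahydrocurcumin 1 by double asymmetric hydrogenation of the β-diketone, which sets both stereocentres. The whole C21 skeleton is bought; no C–C bond is made.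
4. No ring is formed: both arene rings are already in 1, and the six-membered borinate chelate 4 is transient.

Assumption: tetrahydrocurcumin (≥97 %, a catalogue chemical and bulk cosmetic ingredient) is taken as a cheap commercial starting material.

**Step 1**
Reactants: 1 tetrahydrocurcumin (1,7-bis(4-hydroxy-3-methoxyphenyl)heptane-3,5-dione)
Product: 3 (3S,5S)-1,7-bis(4-hydroxy-3-methoxyphenyl)heptane-3,5-diol, via (S)-hexahydrocurcumin 2 (not isolated)
Conditions: RuCl2[(S)-BINAP](dmf)n (1 mol%), H2 (60 atm), degassed MeOH, 50 °C, 48 h; recrystallise
Reagents that add atoms: none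
Why: Noyori Ru–BINAP asymmetric hydrogenation of a β-diketone, in which the first reduction gives the (S)-β-hydroxy ketone 2 and the second, again under control of the (S)-ligand, gives the anti (3S,5S)-diol; the minor enantiomer of 2 ends up as the meso diol, so the anti product is essentially enantiopure, and phenols and arenes are untouched.

**Step 2**
Reactants: 3 (3S,5S)-1,7-bis(4-hydroxy-3-methoxyphenyl)heptane-3,5-diol
Product: 5 (3S,5S)-5-hydroxy-1,7-bis(4-hydroxy-3-methoxyphenyl)heptan-3-yl acetate, via diol borinate complex 4 (not isolated)
Conditions: Ph2B–OCH2CH2NH2 (10 mol%), Ac2O (1.15 equiv), iPr2NEt (1.3 equiv), MeCN, 0 °C → rt; aq. NH4Cl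
Reagents that add atoms: acetic anhydride, CC(=O)OC(C)=O
Why: Proposed new method: the borinic acid condenses reversibly with 3 and, with iPr2NEt, forms the anionic tetracoordinate chelate 4, whose boron-bound alkoxide oxygens are the only anionic O-nucleophiles present (ArOH, pKa ≈ 29 in MeCN against ≈ 18–19 for the ammonium, stays protonated and reacts only slowly with Ac2O without a nucleophilic catalyst), so Ac2O acylates one chelated oxygen, the monoacetate can no longer chelate boron and is released without a second acylation, and because 3 is C2-symmetric either oxygen gives the same compound 5 with both stereocentres untouched; the closest known reaction type is borinic-acid-catalysed regioselective mono-acylation of cis-1,2-diols and simple 1,3-diols with acyl chlorides, and the untested part is an acyclic anti-1,3-diol (twist-boat chelate) carrying two free phenols with an anhydride as donor.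

**Compound list**
1 | tetrahydrocurcumin, 1,7-bis(4-hydroxy-3-methoxyphenyl)heptane-3,5-dione | COc1cc(CCC(=O)CC(=O)CCc2ccc(O)c(OC)c2)ccc1O | starting material
2 | (S)-hexahydrocurcumin, (5S)-5-hydroxy-1,7-bis(4-hydroxy-3-methoxyphenyl)heptan-3-one | COc1cc(CC[C@H](O)CC(=O)CCc2ccc(O)c(OC)c2)ccc1O | intermediate
3 | (3S,5S)-octahydrocurcumin, (3S,5S)-1,7-bis(4-hydroxy-3-methoxyphenyl)heptane-3,5-diol | COc1cc(CC[C@H](O)C[C@H](CCc2ccc(O)c(OC)c2)O)ccc1O | intermediate
4 | N,N-diisopropylethylammonium (4S,6S)-4,6-bis[2-(4-hydroxy-3-methoxyphenyl)ethyl]-2,2-diphenyl-1,3,2-dioxaborinan-2-uide (tetracoordinate diphenylborinate chelate of 3) | O1[C@@H](CCc2ccc(O)c(OC)c2)C[C@H](CCc3ccc(O)c(OC)c3)O[B-]1(c4ccccc4)c5ccccc5.CC[NH+](C(C)C)C(C)C | intermediate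
5 | (3S,5S)-5-hydroxy-1,7-bis(4-hydroxy-3-methoxyphenyl)heptan-3-yl acetate | COc1cc(CC[C@H](O)C[C@H](CCc2ccc(O)c(OC)c2)OC(C)=O)ccc1O | target

**Totals**
Total step count: 2. Longest linear sequence: 2 steps (1 → 3 → 5).

**Steps most likely to fail**
The route has only two steps, so both are ranked.

First, step 2 (the proposed new step). The risks are a weak or slow chelate, because an anti-1,3-diol must bind Ph2B in a twist-boat, background acetylation of the phenols, and some diacetate. The fallback uses known chemistry and replaces catalytic diol activation by a cyclic orthoester. It sets out from 3: triethyl orthoacetate (1.5 equiv) and PPTS (5 mol%) in CH2Cl2 at rt give the cyclic orthoester (4S,6S)-2-ethoxy-4,6-bis[2-(4-hydroxy-3-methoxyphenyl)ethyl]-2-methyl-1,3-dioxane F1. This is opened in the same flask with 80 % aq. AcOH at 0 °C to rt, through the 1,3-dioxan-2-ylium ion and its hemi-orthoester, to the hydroxy acetate. Only a monoester can form, phenols are not acylated (any mixed aryl orthoester hydrolyses back to the phenol), and both ring-opening directions give the same product. The fallback comes back to the route at 5.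

Second, step 1. The risks are stalling at the hydroxy ketone, erosion of the anti:syn ratio, and slow turnover from the strongly enolised, phenol-bearing substrate. The fallback replaces the catalyst-controlled double hydrogenation by a biocatalytic mono-reduction followed by a substrate-directed reduction. It sets out from 1: an (S)-selective ketoreductase picked from a commercial panel (NADP+, i-PrOH, pH 7 buffer with DMSO, 30 °C) gives the β-hydroxy ketone 2, now isolated. Evans–Saksena reduction with Me4NBH(OAc)3 in MeCN/AcOH at −30 °C then delivers hydride intramolecularly from the boron-bound hydroxyl to give the 1,3-anti diol. The fallback comes back to the route at 3 and makes no compound outside the list (F0).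

**Further compounds**
F0 | step 1 | none | none
F1 | step 2 | (4S,6S)-2-ethoxy-4,6-bis[2-(4-hydroxy-3-methoxyphenyl)ethyl]-2-methyl-1,3-dioxane | CCOC1(C)O[C@@H](CCc2ccc(O)c(OC)c2)C[C@H](CCc3ccc(O)c(OC)c3)O1
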